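**Retrosynthetic overview**

The target is 3β-acetoxy-labda-7,13(E)-dien-15-oic acid. C12–C13 is formed last by a B-alkyl Suzuki–Miyaura coupling of a C9 vinyl group with an (E)-3-triflyloxybut-2-enoate; C7=C8 comes from a C7 ketone through its enol triflate; C11=C12 comes from a C11 acyl group.
Key disconnection: C5–C10 together with C8–C9, by an intramolecular Diels–Alder reaction of an acyclic triene. Ring A (closed by C5–C10 across the C1–C4 tether) and ring B are formed together in that step; no carbocycle exists before it.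
Enabling feature: ring B (C5–C10) is at the cyclohexene level, with C5–C10 and C8–C9 as its two para-related σ-bonds. C10 carries CH3 (C20) and C9 carries C11 cis to it, which is an (E)-CH2–C(CH3)=CH–C(=O) dienophile. C5=C6–C7(OSi)=C8(C17) is a 2-silyloxy diene, and C1–C4 with the C4 gem-dimethyl group is a four-carbon tether.
Building blocks: (R)-pantolactone (C2–C5, C18, C19 and the C3 stereocentre), one tert-butyl (E)-3-triflyloxybut-2-enoate used twice (C9–C11/C20 and C13–C16), a ketophosphonate (C6–C8, C17), two Wittig methylene units (C1, C12), and an (S)-4-benzyloxazolidin-2-one on C11 to fix the facial sense.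

Key step: step 11

Remark: labdane numbering (C1–C10 ring carbons, C11–C16 side chain, C17 on C8, C18/C19 on C4, C20 on C10) is used for all compounds, acyclic ones included; TBS = tert-butyldimethylsilyl, Tf = trifluoromethanesulfonyl, 9-BBN = 9-borabicyclo[3.3.1]nonane; the C8 configuration of 17–21 is of no consequence because C8 becomes sp2 in step 15.

**Route**

Step 1
Reactants: 1 (R)-pantolactone [(3R)-3-hydroxy-4,4-dimethyloxolan-2-one]
Product: 2 (3R)-3-(TBS-oxy)-4,4-dimethyloxolan-2-one
Conditions: TBSCl, imidazole, DMF, 23 °C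
Reagents that add atoms: tert-butyldimethylsilyl chloride, CC(C)(C)[Si](C)(C)Cl
Why: Imidazole-promoted silylation (silyl ether formation) of the only hydroxyl protects the future C3 oxygen without touching the stereocentre taken from the chiral pool.

Step 2
Reactants: 2 (3R)-3-(TBS-oxy)-4,4-dimethyloxolan-2-one
Product: 3 (3R)-3-(TBS-oxy)-4,4-dimethyloxolan-2-ol (lactol; both anomers)
Conditions: i-Bu2AlH, CH2Cl2, −78 °C; aq. potassium sodium tartrate
Reagents that add atoms: none
Why: Partial hydride reduction of a lactone stops at the lactol because the tetrahedral aluminate is stable at −78 °C.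

Step 3
Reactants: 3 (3R)-3-(TBS-oxy)-4,4-dimethyloxolan-2-ol
Product: 4 (3S)-3-(TBS-oxy)-2,2-dimethylpent-4-en-1-ol
Conditions: Ph3PCH3Br, n-BuLi, THF, −78 → 0 °C
Reagents that add atoms: methyltriphenylphosphonium bromide, C[P+](c1ccccc1)(c1ccccc1)c1ccccc1.[Br-]
Why: Wittig methylenation of the open hydroxy-aldehyde form of the lactol installs the C1=C2 vinyl group; the lithium alkoxide and low temperature should suppress O→O silyl migration.

Step 4
Reactants: 5 tert-butyl 3-oxobutanoate (tert-butyl acetoacetate)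
Product: 6 tert-butyl (2E)-3-(triflyloxy)but-2-enoate
Conditions: Tf2O, Me4NOH (25% aq.), hexanes, 5 °C
Reagents that add atoms: trifluoromethanesulfonic anhydride, O=S(=O)(OS(=O)(=O)C(F)(F)F)C(F)(F)F
Why: O-Sulfonylation of the acetoacetate enolate with a non-chelating tetramethylammonium counter-ion should give the (E)-enol triflate (triflate trans to the ester), which fixes the later C9=C10 and C13=C14 geometry.

Step 5
Reactants: 6 tert-butyl (2E)-3-(triflyloxy)but-2-enoate
Product: 7 (2E)-3-(triflyloxy)but-2-enoic acid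
Conditions: CF3CO2H, CH2Cl2, 23 °C
Reagents that add atoms: none
Why: Acid-mediated tert-butyl ester cleavage (loss of 2-methylpropene) frees the acid and leaves the enol triflate and its geometry untouched.

Step 6
Reactants: 7 (2E)-3-(triflyloxy)but-2-enoic acid; 8 (4S)-4-benzyl-1,3-oxazolidin-2-one
Product: 10 (4S)-4-benzyl-3-[(2E)-3-(triflyloxy)but-2-enoyl]-1,3-oxazolidin-2-one, via acid chloride 9 (not isolated)
Conditions: (COCl)2, DMF (cat.), CH2Cl2, 0 → 23 °C; then 8 pre-treated with n-BuLi, THF, −78 °C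
Reagents that add atoms: none
Why: Acid chloride formation followed by N-acylation of the lithiated oxazolidinone attaches the chiral auxiliary at −78 °C, where acyl substitution should outrun addition at the β-carbon.

Step 7
Reactants: 4 (3S)-3-(TBS-oxy)-2,2-dimethylpent-4-en-1-ol; 10 (4S)-4-benzyl-3-[(2E)-3-(triflyloxy)but-2-enoyl]-1,3-oxazolidin-2-one
Product: 12 (4S)-4-benzyl-3-[(2E,6S)-6-(TBS-oxy)-8-hydroxy-3,7,7-trimethyloct-2-enoyl]-1,3-oxazolidin-2-one, via bis-boryl adduct 11 (not isolated)
Conditions: 9-BBN (2.2 equiv), THF, 23 °C; then 10, Pd(dppf)Cl2 (5 mol %), AsPh3, K3PO4 (3 M aq.), DMF, 23 °C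
Reagents that add atoms: none
Why: Anti-Markovnikov hydroboration of the terminal vinyl group and B-alkyl Suzuki–Miyaura coupling (oxidative addition of the enol triflate to zerovalent palladium, retention of alkene geometry) form C1–C10 and give the (E)-trisubstituted dienophile.

Step 8
Reactants: 12 hydroxy imide
Product: 13 (4S)-4-benzyl-3-[(2E,6S)-6-(TBS-oxy)-3,7,7-trimethyl-8-oxooct-2-enoyl]-1,3-oxazolidin-2-one
Conditions: (n-Pr4N)RuO4 (5 mol %), N-methylmorpholine N-oxide, 4 Å molecular sieves, CH2Cl2, 23 °C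
Reagents that add atoms: none
Why: Perruthenate-catalysed oxidation of the neopentyl primary alcohol gives an aldehyde that has no α-hydrogen and so can neither epimerise nor enolise.

Step 9
Reactants: 13 aldehyde imide; 14 diethyl (2-oxobutyl)phosphonate
Product: 15 (4S)-4-benzyl-3-[(2E,6S,8E)-6-(TBS-oxy)-3,7,7-trimethyl-10-oxododeca-2,8-dienoyl]-1,3-oxazolidin-2-one
Conditions: LiCl, i-Pr2NEt, MeCN, 23 °C
Reagents that add atoms: none
Why: Horner–Wadsworth–Emmons olefination of the non-enolisable aldehyde under mild LiCl/amine conditions gives the (E)-enone (C5=C6, C7 ketone) and leaves the imide intact.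

Step 10
Reactants: 15 enone imide
Product: 16 (4S)-4-benzyl-3-[(2E,6S,8E,10Z)-6,10-bis(TBS-oxy)-3,7,7-trimethyldodeca-2,8,10-trienoyl]-1,3-oxazolidin-2-one
Conditions: TBSOTf, Et3N, CH2Cl2, −78 → 0 °C
Reagents that add atoms: tert-butyldimethylsilyl trifluoromethanesulfonate, CC(C)(C)[Si](C)(C)OS(=O)(=O)C(F)(F)F
Why: Soft enolisation (silyl enol ether formation) can only occur at C8, because C4 is quaternary, and should give the (Z)-enol ether, i.e. a 2-silyloxy diene with C17 in the outside position.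

Step 11
Reactants: 16 silyloxy-trienoyl imide
Product: 17 trans-decalin cycloadduct: 3β-OTBS, 4,4-dimethyl, 5α-H, 6-ene bearing 7-OTBS, 8β-methyl, 9β-C(=O) (C11) bound to N of (4S)-4-benzyl-1,3-oxazolidin-2-one, 10β-methyl
Conditions: Me2AlCl (2.5 equiv), CH2Cl2 (0.005 M), −40 → 0 °C; aq. potassium sodium tartrate
Reagents that add atoms: none
Why: Me2AlCl binds both imide carbonyls in a cationic chelate that locks the enoyl group s-cis and lowers the LUMO of the C9=C10 alkene, which then undergoes a concerted but asynchronous intramolecular [4+2] cycloaddition with the C5=C6–C7(OTBS)=C8 diene, forming C5–C10 and C8–C9 (type 1 intramolecular Diels–Alder reaction). The closest known reaction type is the dialkylaluminium chloride-promoted intramolecular Diels–Alder reaction of (E)-deca-2,7,9-trienoyl oxazolidinones to trans-fused bicyclo[4.4.0]decenes; the present substrate adds a β-methyl group on the dienophile and a 2-silyloxy group on the diene. Ring A (C1–C5, C10) is closed by the C5–C10 bond across the four-carbon tether C1–C4 in a chair-like array helped by the C4 gem-dimethyl group (Thorpe–Ingold effect), and ring B (C5–C10) is closed as the cyclohexene of the cycloaddition itself. The cis relation of C20 and C11 follows from the (E)-alkene and suprafacial addition; the absolute sense at C9 and C10 follows from the benzyl group of the auxiliary, which shields one face of the chelated dienophile so that the diene adds to the C9 si face; the trans ring fusion (5α-H, 10β-CH3) follows from the endo position of the chelated carbonyl with the tether exo; the 8β-methyl group (erased later) follows from the outside position of C17; the existing C3 silyloxy group lies equatorial in this transition state. The step needs the silyl dienol ether to react as a diene through C5 and C8 and not as a Michael donor through C8; the tether (a C8–C10 bond would need a nine-membered ring), high dilution, the hindered β,β-disubstituted acceptor carbon and a proton-scavenging Lewis acid at low temperature should secure this.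

Step 12
Reactants: 17 cycloadduct imide
Product: 18 primary alcohol: trans-decalin with 3β-OTBS, 4,4-dimethyl, 5α-H, 6-ene bearing 7-OTBS, 8β-methyl, 9β-CH2OH (C11), 10β-methyl
Conditions: LiBH4, MeOH (1 equiv), THF, 0 °C; 1 M NaOH
Reagents that add atoms: none
Why: Reductive cleavage of the N-acyl oxazolidinone (hydride attack at the exocyclic carbonyl) gives the C11 alcohol and returns the auxiliary, while the silyl enol ether is inert to borohydride.

Step 13
Reactants: 18 primary alcohol
Product: 19 aldehyde: as 18 but 9β-CHO (C11)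
Conditions: SO3·pyridine, DMSO, i-Pr2NEt, CH2Cl2, 0 °C
Reagents that add atoms: none
Why: Parikh–Doering oxidation is non-acidic, so the silyl enol ether survives, and the C9 formyl group stays in its equatorial, thermodynamically preferred position.

Step 14
Reactants: 19 aldehyde
Product: 21 keto alkene: trans-decalin with 3β-OTBS, 4,4-dimethyl, 5α-H, 7-oxo, 8β-methyl, 9β-vinyl (C11=C12), 10β-methyl, via enol ether alkene 20 (not isolated)
Conditions: Ph3PCH3Br, n-BuLi, THF, −78 → 0 °C; then 1 M HCl (aq.), THF, 0 °C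
Reagents that add atoms: methyltriphenylphosphonium bromide, C[P+](c1ccccc1)(c1ccccc1)c1ccccc1.[Br-]
Why: Wittig methylenation is carried out while the C7 carbonyl is still masked, and the acid work-up then hydrolyses the silyl enol ether (protonation at C6) to the C7 ketone without cleaving the hindered C3 silyl ether.

Step 15
Reactants: 21 keto alkene
Product: 22 enol triflate: trans-decalin with 3β-OTBS, 4,4-dimethyl, 5α-H, 7-ene bearing 7-OTf and 8-methyl, 9β-vinyl, 10β-methyl
Conditions: Tf2O, 2,6-di-tert-butyl-4-methylpyridine, CH2Cl2, 0 → 23 °C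
Reagents that add atoms: trifluoromethanesulfonic anhydride, O=S(=O)(OS(=O)(=O)C(F)(F)F)C(F)(F)F
Why: Enol triflate formation through the O-triflylated ketone and proton loss to a hindered pyridine should favour the more substituted C7=C8 isomer (Zaitsev-type elimination, away from the congested C5/C6 side), which places the alkene where the target has it.

Step 16
Reactants: 22 enol triflate
Product: 23 diene: trans-decalin with 3β-OTBS, 4,4-dimethyl, 5α-H, 7-ene, 8-methyl, 9β-vinyl, 10β-methyl
Conditions: Pd(OAc)2 (5 mol %), PPh3, HCO2H, n-Bu3N, DMF, 60 °C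
Reagents that add atoms: none
Why: Palladium-catalysed formate reduction of the alkenyl triflate (oxidative addition to zerovalent palladium, decarboxylation of formate, reductive elimination) replaces OTf by H without moving the double bond.

Step 17
Reactants: 23 silyl ether diene
Product: 24 alcohol: as 23 but 3β-OH
Conditions: n-Bu4NF, THF, 50 °C
Reagents that add atoms: none
Why: Fluoride-induced desilylation frees the hindered equatorial C3 hydroxyl and affects nothing else.

Step 18
Reactants: 24 alcohol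
Product: 25 acetate: trans-decalin with 3β-OAc, 4,4-dimethyl, 5α-H, 7-ene, 8-methyl, 9β-vinyl, 10β-methyl
Conditions: Ac2O, pyridine, 4-(dimethylamino)pyridine (cat.), 23 °C
Reagents that add atoms: acetic anhydride, CC(=O)OC(C)=O
Why: Nucleophile-catalysed acylation installs the C3 acetate of the target before the acid is introduced, so no differentiation of hydroxyl and carboxyl is needed later.

Step 19
Reactants: 25 acetate; 6 tert-butyl (2E)-3-(triflyloxy)but-2-enoate
Product: 27 tert-butyl 3β-acetoxy-labda-7,13(E)-dien-15-oate, via B-alkyl-9-BBN 26 (not isolated)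
Conditions: 9-BBN, THF, 23 °C; then 6, Pd(dppf)Cl2 (5 mol %), AsPh3, K3PO4 (3 M aq.), DMF, 23 °C
Reagents that add atoms: none
Why: 9-BBN hydroborates only the monosubstituted C11=C12 alkene (boron on C12), and B-alkyl Suzuki–Miyaura coupling with the (E)-enol triflate forms C12–C13 with retention, setting the 13E geometry.

Step 20
Reactants: 27 tert-butyl ester
Product: 29 3β-acetoxy-labda-7,13(E)-dien-15-oic acid (target), via trimethylsilyl ester 28 (not isolated)
Conditions: Me3SiOTf, 2,6-lutidine, CH2Cl2, 0 °C; then H2O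
Reagents that add atoms: none
Why: Silyl triflate-mediated tert-butyl ester cleavage (loss of 2-methylpropene under buffered, non-protic conditions) followed by hydrolysis of the silyl ester frees the acid without touching the acetate or isomerising the C7=C8 alkene.

**Compound list**

1 | (R)-pantolactone | CC1(C)COC(=O)[C@@H]1O | starting material
2 | (3R)-3-(TBS-oxy)-4,4-dimethyloxolan-2-one | CC1(C)COC(=O)[C@@H]1O[Si](C)(C)C(C)(C)C | intermediate
3 | (3R)-3-(TBS-oxy)-4,4-dimethyloxolan-2-ol | CC1(C)COC(O)[C@@H]1O[Si](C)(C)C(C)(C)C | intermediate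
4 | (3S)-3-(TBS-oxy)-2,2-dimethylpent-4-en-1-ol | C=C[C@H](O[Si](C)(C)C(C)(C)C)C(C)(C)CO | intermediate
5 | tert-butyl 3-oxobutanoate | CC(=O)CC(=O)OC(C)(C)C | starting material
6 | tert-butyl (2E)-3-(triflyloxy)but-2-enoate | FC(F)(F)S(=O)(=O)O/C(C)=C/C(=O)OC(C)(C)C | intermediate
7 | (2E)-3-(triflyloxy)but-2-enoic acid | FC(F)(F)S(=O)(=O)O/C(C)=C/C(=O)O | intermediate
8 | (4S)-4-benzyl-1,3-oxazolidin-2-one | O=C1N[C@@H](Cc2ccccc2)CO1 | starting material
9 | (2E)-3-(triflyloxy)but-2-enoyl chloride | FC(F)(F)S(=O)(=O)O/C(C)=C/C(=O)Cl | intermediate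
10 | (4S)-4-benzyl-3-[(2E)-3-(triflyloxy)but-2-enoyl]-1,3-oxazolidin-2-one | FC(F)(F)S(=O)(=O)O/C(C)=C/C(=O)N1[C@@H](Cc2ccccc2)COC1=O | intermediate
11 | bis-boryl adduct of 4 (C1–B and O–B 9-BBN) | CC(C)(COB1C2CCCC1CCC2)[C@@H](O[Si](C)(C)C(C)(C)C)CCB1C2CCCC1CCC2 | intermediate
12 | (4S)-4-benzyl-3-[(2E,6S)-6-(TBS-oxy)-8-hydroxy-3,7,7-trimethyloct-2-enoyl]-1,3-oxazolidin-2-one | OCC(C)(C)[C@@H](O[Si](C)(C)C(C)(C)C)CC/C(C)=C/C(=O)N1[C@@H](Cc2ccccc2)COC1=O | intermediate
13 | (4S)-4-benzyl-3-[(2E,6S)-6-(TBS-oxy)-3,7,7-trimethyl-8-oxooct-2-enoyl]-1,3-oxazolidin-2-one | O=CC(C)(C)[C@@H](O[Si](C)(C)C(C)(C)C)CC/C(C)=C/C(=O)N1[C@@H](Cc2ccccc2)COC1=O | intermediate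
14 | diethyl (2-oxobutyl)phosphonate | CCC(=O)CP(=O)(OCC)OCC | starting material
15 | (4S)-4-benzyl-3-[(2E,6S,8E)-6-(TBS-oxy)-3,7,7-trimethyl-10-oxododeca-2,8-dienoyl]-1,3-oxazolidin-2-one | CCC(=O)/C=C/C(C)(C)[C@@H](O[Si](C)(C)C(C)(C)C)CC/C(C)=C/C(=O)N1[C@@H](Cc2ccccc2)COC1=O | intermediate
16 | (4S)-4-benzyl-3-[(2E,6S,8E,10Z)-6,10-bis(TBS-oxy)-3,7,7-trimethyldodeca-2,8,10-trienoyl]-1,3-oxazolidin-2-one | C/C=C(O[Si](C)(C)C(C)(C)C)/C=C/C(C)(C)[C@@H](O[Si](C)(C)C(C)(C)C)CC/C(C)=C/C(=O)N1[C@@H](Cc2ccccc2)COC1=O | intermediate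
17 | trans-decalin cycloadduct (3β,7-bis-OTBS, 6-ene, 8β-methyl, 9β-acyl oxazolidinone) | CC(C)(C)[Si](C)(C)O[C@H]1CC[C@]2(C)[C@@H](C(=O)N3[C@@H](Cc4ccccc4)COC3=O)[C@@H](C)C(O[Si](C)(C)C(C)(C)C)=C[C@H]2C1(C)C | intermediate
18 | C11 alcohol (3β,7-bis-OTBS, 6-ene, 8β-methyl, 9β-CH2OH) | CC(C)(C)[Si](C)(C)O[C@H]1CC[C@]2(C)[C@@H](CO)[C@@H](C)C(O[Si](C)(C)C(C)(C)C)=C[C@H]2C1(C)C | intermediate
19 | C11 aldehyde (3β,7-bis-OTBS, 6-ene, 8β-methyl, 9β-CHO) | CC(C)(C)[Si](C)(C)O[C@H]1CC[C@]2(C)[C@@H](C=O)[C@@H](C)C(O[Si](C)(C)C(C)(C)C)=C[C@H]2C1(C)C | intermediate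
20 | enol ether alkene (3β,7-bis-OTBS, 6-ene, 8β-methyl, 9β-vinyl) | CC(C)(C)[Si](C)(C)O[C@H]1CC[C@]2(C)[C@@H](C=C)[C@@H](C)C(O[Si](C)(C)C(C)(C)C)=C[C@H]2C1(C)C | intermediate
21 | keto alkene (3β-OTBS, 7-oxo, 8β-methyl, 9β-vinyl) | CC(C)(C)[Si](C)(C)O[C@H]1CC[C@]2(C)[C@@H](C=C)[C@@H](C)C(=O)C[C@H]2C1(C)C | intermediate
22 | enol triflate (3β-OTBS, 7-ene, 7-OTf, 8-methyl, 9β-vinyl) | CC(C)(C)[Si](C)(C)O[C@H]1CC[C@]2(C)[C@@H](C=C)C(C)=C(OS(=O)(=O)C(F)(F)F)C[C@H]2C1(C)C | intermediate
23 | diene (3β-OTBS, 7-ene, 8-methyl, 9β-vinyl) | CC(C)(C)[Si](C)(C)O[C@H]1CC[C@]2(C)[C@@H](C=C)C(C)=CC[C@H]2C1(C)C | intermediate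
24 | dienol (3β-OH, 7-ene, 8-methyl, 9β-vinyl) | O[C@H]1CC[C@]2(C)[C@@H](C=C)C(C)=CC[C@H]2C1(C)C | intermediate
25 | diene acetate (3β-OAc, 7-ene, 8-methyl, 9β-vinyl) | CC(=O)O[C@H]1CC[C@]2(C)[C@@H](C=C)C(C)=CC[C@H]2C1(C)C | intermediate
26 | B-alkyl-9-BBN of 25 (boron on C12) | CC(=O)O[C@H]1CC[C@]2(C)[C@@H](CCB3C4CCCC3CCC4)C(C)=CC[C@H]2C1(C)C | intermediate
27 | tert-butyl 3β-acetoxy-labda-7,13(E)-dien-15-oate | CC(=O)O[C@H]1CC[C@]2(C)[C@@H](CC/C(C)=C/C(=O)OC(C)(C)C)C(C)=CC[C@H]2C1(C)C | intermediate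
28 | trimethylsilyl 3β-acetoxy-labda-7,13(E)-dien-15-oate | CC(=O)O[C@H]1CC[C@]2(C)[C@@H](CC/C(C)=C/C(=O)O[Si](C)(C)C)C(C)=CC[C@H]2C1(C)C | intermediate
29 | 3β-acetoxy-labda-7,13(E)-dien-15-oic acid | CC(=O)O[C@H]1CC[C@]2(C)[C@@H](CC/C(C)=C/C(=O)O)C(C)=CC[C@H]2C1(C)C | target

**Step count and risks**

Total step count: 20. Longest linear sequence: 17 steps (steps 1–3 then 7–20 from 1; equally steps 4–20 from 5).

Steps most likely to fail:

1. Step 11. The silyl dienol ether may be consumed by the Lewis acid (desilylation, or intermolecular Michael-type attack through C8) before the hindered cycloaddition takes place. Fallback, leaving from 13 and rejoining at 21: no oxygen is carried at C7 through the cycloaddition. Julia–Kocienski olefination of 13 with 1-phenyl-5-[(2E)-but-2-en-1-ylsulfonyl]-1H-tetrazole (KN(SiMe3)2, THF, −78 °C) would give the all-carbon (2E,8E,10E)-trienoyl imide F1. Its Me2AlCl-promoted intramolecular Diels–Alder reaction (CH2Cl2, −30 °C), the standard substrate type for this auxiliary, should give the 6-ene cycloadduct F2. LiBH4 would then give the C11 alcohol F3. Hydroboration with BH3·SMe2 followed by NaOH/H2O2, with boron going to C7 (the alkene carbon remote from the quaternary C4 and C10), would give the 7α,11-diol F4. Parikh–Doering oxidation of both hydroxyls would give the keto aldehyde F5, and one equivalent of Ph3P=CH2 at −78 °C should olefinate only the aldehyde and give 21.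

2. Step 15. Proton loss towards C6 instead of C8 during triflation would give poor regioselectivity and hence the 6-ene after reduction. Fallback, leaving from 21 and rejoining at 23: condensation of 21 with 4-methylbenzenesulfonohydrazide (EtOH, 60 °C) gives the tosylhydrazone F6. An aprotic Bamford–Stevens reaction (NaOMe, diglyme, 160 °C) then forms the C7 carbene, whose 1,2-hydride shift from the tertiary C8–H should give 23 directly, with no enol derivative involved.

3. Step 12. Hydride may attack the ring carbonyl of the auxiliary (ring opening instead of acyl cleavage), because the exocyclic acyl group on C9 is flanked by C8 and the quaternary C10. Fallback, leaving from 17 and rejoining at 18: LiSEt (from EtSH and n-BuLi, THF, 0 °C), a small nucleophile selective for the exocyclic carbonyl, would give the S-ethyl thioester F7, which i-Bu2AlH (CH2Cl2, −78 → 0 °C) reduces to 18.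

Further compounds
F1 | step 11 | (4S)-4-benzyl-3-[(2E,6S,8E,10E)-6-(TBS-oxy)-3,7,7-trimethyldodeca-2,8,10-trienoyl]-1,3-oxazolidin-2-one | C/C=C/C=C/C(C)(C)[C@@H](O[Si](C)(C)C(C)(C)C)CC/C(C)=C/C(=O)N1[C@@H](Cc2ccccc2)COC1=O
F2 | step 11 | trans-decalin cycloadduct (3β-OTBS, 6-ene, 8β-methyl, 9β-acyl oxazolidinone) | CC(C)(C)[Si](C)(C)O[C@H]1CC[C@]2(C)[C@@H](C(=O)N3[C@@H](Cc4ccccc4)COC3=O)[C@@H](C)C=C[C@H]2C1(C)C
F3 | step 11 | C11 alcohol (3β-OTBS, 6-ene, 8β-methyl, 9β-CH2OH) | CC(C)(C)[Si](C)(C)O[C@H]1CC[C@]2(C)[C@@H](CO)[C@@H](C)C=C[C@H]2C1(C)C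
F4 | step 11 | 7α,11-diol (3β-OTBS, 8β-methyl) | CC(C)(C)[Si](C)(C)O[C@H]1CC[C@]2(C)[C@@H](CO)[C@@H](C)[C@H](O)C[C@H]2C1(C)C
F5 | step 11 | keto aldehyde (3β-OTBS, 7-oxo, 8β-methyl, 9β-CHO) | CC(C)(C)[Si](C)(C)O[C@H]1CC[C@]2(C)[C@@H](C=O)[C@@H](C)C(=O)C[C@H]2C1(C)C
F6 | step 15 | C7 tosylhydrazone of 21 | CC(C)(C)[Si](C)(C)O[C@H]1CC[C@]2(C)[C@@H](C=C)[C@@H](C)C(=NNS(=O)(=O)c3ccc(C)cc3)C[C@H]2C1(C)C
F7 | step 12 | S-ethyl thioester at C11 (3β,7-bis-OTBS, 6-ene, 8β-methyl) | CC(C)(C)[Si](C)(C)O[C@H]1CC[C@]2(C)[C@@H](C(=O)SCC)[C@@H](C)C(O[Si](C)(C)C(C)(C)C)=C[C@H]2C1(C)C
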